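## Retrosynthetic overview

1. The catechol comes last, by ortho-oxygenation of the C12 phenol at C11. The C2 acetate comes from hydroboration of a C2=C3 alkene, and that alkene closes ring A last, by ring-closing metathesis of an allyl group on C10 and a vinyl group on C4.
2. The 7,20-ether bridge comes from acid-mediated addition of the C20 hydroxyl to a C6=C7 styrene in a 1,2-dihydronaphthalene.
3. The strategy rests on one feature: when C20 is the ester carbon of a lactone on the C7 allylic oxygen, the array C10=C20–O–C7–C6=C5 is a 1,5-diene. A [3,3] shift then forms C5–C10, breaks C7–O, and closes carbocyclic ring B (C5–C10) with both of its stereocentres.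
4. The lactone, a 4-allyl-1-alkenylisochroman-3-one, comes from thymol (arylacetic acid, formylation para to OMe), a catalytic asymmetric alkenylzinc addition that sets C7, lactonisation and allylation.
5. Ring order: arene (ring C, from thymol), temporary lactone, ring B (step 11), ether bridge (step 13), ring A (step 14).

Key step: step 11

Remark: atom numbers C1–C20 in the text follow abietane numbering. The phenol is carried as its methyl ether and released by thiolate before acetylation, because Lewis-acidic demethylation would open the p-alkoxybenzylic 7,20-ether. Compounds 15 to 21 carry a p-methoxybenzylic, allylic C7–O bond and are to be kept away from acid (triethylamine-deactivated silica).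

## Route

Step 1
Reactants: 1 thymol
Product: 2 thymol methyl ether (1-isopropyl-2-methoxy-4-methylbenzene)
Conditions: MeI, K2CO3, acetone, reflux
Reagents that add atoms: iodomethane, CI
Why: Williamson ether synthesis on the phenoxide, the only nucleophilic site.

Step 2
Reactants: 2 thymol methyl ether
Product: 4 2-(4-isopropyl-3-methoxyphenyl)acetic acid, via benzylpotassium 3 (not isolated)
Conditions: n-BuLi, KOtBu, 2,2,6,6-tetramethylpiperidine, THF, −78 °C; cannulation into CO2-saturated THF, −78 °C; aq. HCl
Reagents that add atoms: carbon dioxide, O=C=O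
Why: Lateral (benzylic) metalation with the mixed lithium–potassium amide base should settle on the primary benzylic methyl (the amine shuttles any ring-metalated species to the benzyl anion, and the isopropyl methine is kinetically inert), and carboxylation of the benzyl anion gives the arylacetic acid.

Step 3
Reactants: 4 2-(4-isopropyl-3-methoxyphenyl)acetic acid
Product: 5 methyl 2-(4-isopropyl-3-methoxyphenyl)acetate
Conditions: MeOH, H2SO4 (cat.), reflux
Reagents that add atoms: methanol, CO
Why: Fischer esterification, which masks the acid for the Lewis-acid step that follows.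

Step 4
Reactants: 5 methyl 2-(4-isopropyl-3-methoxyphenyl)acetate
Product: 7 methyl 2-(2-formyl-4-isopropyl-5-methoxyphenyl)acetate, via chloro(methoxy)methyl arene 6 (not isolated)
Conditions: Cl2CHOMe, TiCl4, CH2Cl2, −10 to 0 °C; ice water
Reagents that add atoms: dichloromethyl methyl ether, COC(Cl)Cl; water, O
Why: Rieche formylation is expected para to the methoxy group (the ortho site between OMe and the side chain is the more hindered), which places the aldehyde carbon (C7) ortho to the acetate side chain.

Step 5
Reactants: 8 2,2-dimethylbut-3-enoic acid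
Product: 9 2,2-dimethylbut-3-en-1-ol
Conditions: LiAlH4, Et2O, 0 °C to reflux; aq. NaOH work-up
Reagents that add atoms: none
Why: Hydride reduction of the carboxylic acid; the isolated alkene is not touched.

Step 6
Reactants: 9 2,2-dimethylbut-3-en-1-ol
Product: 10 2,2-dimethylbut-3-enal
Conditions: (COCl)2, DMSO, CH2Cl2, −78 °C; Et3N, −78 to 0 °C
Reagents that add atoms: none
Why: Swern oxidation to an aldehyde that cannot enolise (quaternary α-carbon), so no double-bond migration is possible; the volatile product is carried on as a solution.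

Step 7
Reactants: 10 2,2-dimethylbut-3-enal
Product: 11 3,3-dimethylpent-1-en-4-yne
Conditions: dimethyl (1-diazo-2-oxopropyl)phosphonate, K2CO3, MeOH, 0 °C to rt; extraction into pentane
Reagents that add atoms: dimethyl (1-diazo-2-oxopropyl)phosphonate, COP(=O)(OC)C(=[N+]=[N-])C(C)=O
Why: Ohira–Bestmann (Seyferth–Gilbert type) one-carbon homologation, well suited to non-enolisable aldehydes; the enyne is used as a titrated solution.

Step 8
Reactants: 11 3,3-dimethylpent-1-en-4-yne; 7 methyl 2-(2-formyl-4-isopropyl-5-methoxyphenyl)acetate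
Product: 15 methyl 2-{2-[(1S,2E)-1-hydroxy-4,4-dimethylhexa-2,5-dienyl]-4-isopropyl-5-methoxyphenyl}acetate, via alkenyl(dicyclohexyl)borane 12 (not isolated), via alkenyl(methyl)zinc 13 (not isolated), via methylzinc alkoxide 14 (not isolated)
Conditions: Cy2BH (from BH3·SMe2 and cyclohexene), toluene, 0 °C to rt; Me2Zn, −78 °C; (−)-3-exo-morpholinoisoborneol (5 mol%); 7, −20 to 0 °C; aq. NH4Cl
Reagents that add atoms: none
Why: Syn hydroboration of the terminal alkyne (faster than that of the vinyl group on the quaternary carbon) fixes the E geometry, boron-to-zinc exchange gives an ester-tolerant alkenylzinc, and the amino-alcohol-catalysed asymmetric alkenylzinc addition is expected, by analogy with dialkylzinc additions under this ligand, to attack the Si face of the aldehyde and set C7 as S.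

Step 9
Reactants: 15 methyl 2-{2-[(1S,2E)-1-hydroxy-4,4-dimethylhexa-2,5-dienyl]-4-isopropyl-5-methoxyphenyl}acetate
Product: 16 (1S)-1-[(E)-3,3-dimethylpenta-1,4-dienyl]-7-isopropyl-6-methoxyisochroman-3-one
Conditions: DBU (0.2 equiv), 4 Å molecular sieves, toluene, 40 °C
Reagents that add atoms: none
Why: Base-catalysed intramolecular transesterification (lactonisation) of the ortho-disposed alcohol and ester to the six-membered benzo lactone; acid is avoided because the carbinol would ionise and racemise.

Step 10
Reactants: 16 (1S)-1-[(E)-3,3-dimethylpenta-1,4-dienyl]-7-isopropyl-6-methoxyisochroman-3-one; 17 allyl bromide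
Product: 19 (1S)-4-allyl-1-[(E)-3,3-dimethylpenta-1,4-dienyl]-7-isopropyl-6-methoxyisochroman-3-one (both C4 epimers), via lithium enolate 18 (not isolated)
Conditions: LiN(SiMe3)2 (1.05 equiv), THF, −78 °C; allyl bromide, −78 to −30 °C
Reagents that add atoms: none
Why: Enolate alkylation at the benzylic α-carbon C10, the only acidic position; the epimer ratio at this carbon does not matter because it becomes trigonal in step 11.

Step 11
Reactants: 19 (1S)-4-allyl-1-[(E)-3,3-dimethylpenta-1,4-dienyl]-7-isopropyl-6-methoxyisochroman-3-one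
Product: 23 (1R,2S)-1-allyl-6-isopropyl-7-methoxy-2-(2-methylbut-3-en-2-yl)-1,2-dihydronaphthalene-1-carboxylic acid, via lithium enolate 20 (not isolated), via silyl ketene acetal 21 (not isolated), via trimethylsilyl ester 22 (not isolated)
Conditions: LDA, THF, −78 °C; Me3SiCl/Et3N, −78 °C to rt; then 65 °C; H2O, pH 4–5 buffer
Reagents that add atoms: none
Why: Deprotonation at C10 and O-silylation give cyclic silyl ketene acetal 21, in which C10=C20–O–C7–C6=C5 is a 1,5-diene; on warming a concerted [3,3] sigmatropic shift (Ireland–Claisen rearrangement) forms C5–C10 as C7–O breaks, and hydrolysis of silyl ester 22 gives the acid. The closest known reaction is the Ireland–Claisen ring contraction of 6-alkenyl δ-lactone silyl ketene acetals, applied here to a benzo-fused member of that class. Ring B closes as a six-membered carbocycle by this pericyclic bond formation between the 1,4-related lactone carbons C10 and (through its vinyl group) C7, the O–C20 unit leaving the ring as the exocyclic carboxyl group; because the ketene acetal and the carbinol carbon sit in one ring, only a boat transition state bridged by the arene is possible. C5 is set by suprafacial transfer from C7 (the new bond forms on the alkene face from which oxygen departs), and C10 by the E alkene in the enforced boat, which puts C4 on the same side of ring B as the carboxyl carbon, the later trans A/B fusion. The step needs the concerted shift to outrun heterolysis of the p-methoxybenzylic allylic C7–O bond, and O- rather than C-silylation; the Lewis-acid-free, weakly polar medium and the styrene conjugation gained in the new C6=C7 bond should favour the former, and the fully substituted enolate carbon the latter.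

Step 12
Reactants: 23 (1R,2S)-1-allyl-6-isopropyl-7-methoxy-2-(2-methylbut-3-en-2-yl)-1,2-dihydronaphthalene-1-carboxylic acid
Product: 24 [(1R,2S)-1-allyl-6-isopropyl-7-methoxy-2-(2-methylbut-3-en-2-yl)-1,2-dihydronaphthalen-1-yl]methanol
Conditions: LiAlH4, THF, 0 °C to reflux; Rochelle salt
Reagents that add atoms: none
Why: Hydride reduction of the hindered neopentyl acid to the C20 primary alcohol; the three alkenes and the aryl ether are inert.

Step 13
Reactants: 24 [(1R,2S)-1-allyl-6-isopropyl-7-methoxy-2-(2-methylbut-3-en-2-yl)-1,2-dihydronaphthalen-1-yl]methanol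
Product: 25 4-allyl-7-isopropyl-6-methoxy-9-(2-methylbut-3-en-2-yl)-3,4-dihydro-1H-1,4-ethanoisochromene (7β,20-ether with 5α-H)
Conditions: TfOH (5 mol%), CH2Cl2 (0.01 M), −20 to 0 °C; Et3N
Reagents that add atoms: none
Why: Brønsted-acid-catalysed intramolecular hydroalkoxylation: protonation at C6 gives the p-methoxybenzylic C7 cation, which the C20 hydroxyl captures; the one-carbon tether can reach only the face of ring B that carries C20, so C7 is set as the 7β-ether, and the monosubstituted alkenes are not protonated at this temperature.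

Step 14
Reactants: 25 4-allyl-7-isopropyl-6-methoxy-9-(2-methylbut-3-en-2-yl)-3,4-dihydro-1H-1,4-ethanoisochromene
Product: 26 7β,20-epoxy-12-methoxyabieta-2,8,11,13-tetraene
Conditions: second-generation Grubbs catalyst RuCl2(=CHPh)(H2IMes)(PCy3) (5 mol%), CH2Cl2, 40 °C
Reagents that add atoms: none
Why: Ring-closing metathesis of the allyl group on C10 and the vinyl group on C4, which are gauche about the C10–C5 bond, closes ring A as a cyclohexene with loss of ethylene.

Step 15
Reactants: 26 7β,20-epoxy-12-methoxyabieta-2,8,11,13-tetraene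
Product: 28 7β,20-epoxy-12-methoxyabieta-8,11,13-trien-2α-ol, via B-alkyl-9-borabicyclononane 27 (not isolated)
Conditions: 9-BBN, THF, 65 °C; then NaOH, H2O2, 0 °C to rt
Reagents that add atoms: hydrogen peroxide, OO
Why: Hydroboration–oxidation: the bulky borane should add boron to C2, the alkene carbon remote from quaternary C4, from the α face opposite the axial C20 bridge and the axial 4β-methyl, and oxidation with retention then gives the equatorial 2α-alcohol.

Step 16
Reactants: 28 7β,20-epoxy-12-methoxyabieta-8,11,13-trien-2α-ol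
Product: 29 7β,20-epoxyabieta-8,11,13-triene-2α,12-diol
Conditions: NaSEt, DMF, 130 °C; aq. HCl to pH 5
Reagents that add atoms: none
Why: Nucleophilic (SN2 at methyl) cleavage of the aryl methyl ether by ethanethiolate; the 7,20-ether is safe because its carbons are a bridgehead and a neopentyl centre and no Lewis acid is present.

Step 17
Reactants: 29 7β,20-epoxyabieta-8,11,13-triene-2α,12-diol
Product: 30 7β,20-epoxyabieta-8,11,13-triene-2α,12-diyl diacetate
Conditions: Ac2O, pyridine, DMAP (cat.), CH2Cl2, rt
Reagents that add atoms: acetic anhydride, CC(=O)OC(C)=O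
Why: DMAP-catalysed acyl transfer to both hydroxyl groups.

Step 18
Reactants: 30 7β,20-epoxyabieta-8,11,13-triene-2α,12-diyl diacetate
Product: 31 2α-acetoxy-7β,20-epoxyabieta-8,11,13-trien-12-ol
Conditions: NH4OAc, MeOH/H2O 4:1, rt
Reagents that add atoms: none
Why: Chemoselective solvolysis of the aryl acetate, whose phenoxide is the far better leaving group, leaving the secondary alkyl acetate in place.

Step 19
Reactants: 31 2α-acetoxy-7β,20-epoxyabieta-8,11,13-trien-12-ol
Product: 33 2α-acetoxy-7β,20-epoxyabieta-8,11,13-triene-11,12-diol (target), via ortho-quinone 32 (not isolated)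
Conditions: IBX, DMF, rt, argon; then aq. Na2S2O4
Reagents that add atoms: 2-iodoxybenzoic acid (IBX), O=C1OI(=O)(O)c2ccccc12
Why: IBX ortho-oxygenation of the phenol at C11, its only free ortho position, should give the 11,12-quinone, which dithionite reduces in the same flask to the catechol; the quinone cannot tautomerise to a quinone methide because C7 is a bridgehead.

## Compound list

1 | thymol | Cc1ccc(C(C)C)c(O)c1 | starting material
2 | thymol methyl ether (1-isopropyl-2-methoxy-4-methylbenzene) | Cc1ccc(C(C)C)c(OC)c1 | intermediate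
3 | (4-isopropyl-3-methoxybenzyl)potassium (not isolated) | [K+].[CH2-]c1ccc(C(C)C)c(OC)c1 | intermediate
4 | 2-(4-isopropyl-3-methoxyphenyl)acetic acid | OC(=O)Cc1ccc(C(C)C)c(OC)c1 | intermediate
5 | methyl 2-(4-isopropyl-3-methoxyphenyl)acetate | COC(=O)Cc1ccc(C(C)C)c(OC)c1 | intermediate
6 | methyl 2-{2-[chloro(methoxy)methyl]-4-isopropyl-5-methoxyphenyl}acetate (not isolated) | COC(=O)Cc1cc(OC)c(C(C)C)cc1C(Cl)OC | intermediate
7 | methyl 2-(2-formyl-4-isopropyl-5-methoxyphenyl)acetate | COC(=O)Cc1cc(OC)c(C(C)C)cc1C=O | intermediate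
8 | 2,2-dimethylbut-3-enoic acid | C=CC(C)(C)C(=O)O | starting material
9 | 2,2-dimethylbut-3-en-1-ol | C=CC(C)(C)CO | intermediate
10 | 2,2-dimethylbut-3-enal | C=CC(C)(C)C=O | intermediate
11 | 3,3-dimethylpent-1-en-4-yne | C=CC(C)(C)C#C | intermediate
12 | dicyclohexyl[(E)-3,3-dimethylpenta-1,4-dienyl]borane (not isolated) | C=CC(C)(C)/C=C/B(C1CCCCC1)C1CCCCC1 | intermediate
13 | [(E)-3,3-dimethylpenta-1,4-dienyl](methyl)zinc (not isolated) | C=CC(C)(C)/C=C/[Zn]C | intermediate
14 | methylzinc alkoxide of 15 (not isolated) | COC(=O)Cc1cc(OC)c(C(C)C)cc1[C@@H](O[Zn]C)/C=C/C(C)(C)C=C | intermediate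
15 | methyl 2-{2-[(1S,2E)-1-hydroxy-4,4-dimethylhexa-2,5-dienyl]-4-isopropyl-5-methoxyphenyl}acetate | COC(=O)Cc1cc(OC)c(C(C)C)cc1[C@@H](O)/C=C/C(C)(C)C=C | intermediate
16 | (1S)-1-[(E)-3,3-dimethylpenta-1,4-dienyl]-7-isopropyl-6-methoxyisochroman-3-one | O=C1Cc2cc(OC)c(C(C)C)cc2[C@H](/C=C/C(C)(C)C=C)O1 | intermediate
17 | allyl bromide | C=CCBr | starting material
18 | lithium enolate of 16 (not isolated) | [Li]OC1=Cc2cc(OC)c(C(C)C)cc2[C@H](/C=C/C(C)(C)C=C)O1 | intermediate
19 | (1S)-4-allyl-1-[(E)-3,3-dimethylpenta-1,4-dienyl]-7-isopropyl-6-methoxyisochroman-3-one (both C4 epimers) | C=CCC1C(=O)O[C@@H](/C=C/C(C)(C)C=C)c2cc(C(C)C)c(OC)cc12 | intermediate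
20 | lithium enolate of 19 (not isolated) | C=CCC1=C(O[Li])O[C@@H](/C=C/C(C)(C)C=C)c2cc(C(C)C)c(OC)cc12 | intermediate
21 | (1S)-4-allyl-1-[(E)-3,3-dimethylpenta-1,4-dienyl]-7-isopropyl-6-methoxy-3-(trimethylsilyloxy)-1H-isochromene (not isolated) | C=CCC1=C(O[Si](C)(C)C)O[C@@H](/C=C/C(C)(C)C=C)c2cc(C(C)C)c(OC)cc12 | intermediate
22 | trimethylsilyl ester of 23 (not isolated) | C[Si](C)(C)OC(=O)[C@]1(CC=C)[C@H](C(C)(C)C=C)C=Cc2cc(C(C)C)c(OC)cc12 | intermediate
23 | (1R,2S)-1-allyl-6-isopropyl-7-methoxy-2-(2-methylbut-3-en-2-yl)-1,2-dihydronaphthalene-1-carboxylic acid | OC(=O)[C@]1(CC=C)[C@H](C(C)(C)C=C)C=Cc2cc(C(C)C)c(OC)cc12 | intermediate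
24 | [(1R,2S)-1-allyl-6-isopropyl-7-methoxy-2-(2-methylbut-3-en-2-yl)-1,2-dihydronaphthalen-1-yl]methanol | OC[C@]1(CC=C)[C@H](C(C)(C)C=C)C=Cc2cc(C(C)C)c(OC)cc12 | intermediate
25 | 4-allyl-7-isopropyl-6-methoxy-9-(2-methylbut-3-en-2-yl)-3,4-dihydro-1H-1,4-ethanoisochromene (7β,20-ether, 5α-H; the tert-alkyl group on C5 syn to the oxygen bridge) | C=CC(C)(C)[C@@H]2C[C@@H]3OC[C@@]2(CC=C)c1c3cc(C(C)C)c(OC)c1 | intermediate
26 | 7β,20-epoxy-12-methoxyabieta-2,8,11,13-tetraene | C1=CC(C)(C)[C@@H]2C[C@@H]3OC[C@@]2(C1)c1c3cc(C(C)C)c(OC)c1 | intermediate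
27 | 2α-(9-borabicyclo[3.3.1]nonan-9-yl)-7β,20-epoxy-12-methoxyabieta-8,11,13-triene (not isolated) | C1CC2CCCC(C1)B2[C@H]1CC(C)(C)[C@@H]2C[C@@H]3OC[C@@]2(C1)c1c3cc(C(C)C)c(OC)c1 | intermediate
28 | 7β,20-epoxy-12-methoxyabieta-8,11,13-trien-2α-ol | O[C@H]1CC(C)(C)[C@@H]2C[C@@H]3OC[C@@]2(C1)c1c3cc(C(C)C)c(OC)c1 | intermediate
29 | 7β,20-epoxyabieta-8,11,13-triene-2α,12-diol | O[C@H]1CC(C)(C)[C@@H]2C[C@@H]3OC[C@@]2(C1)c1c3cc(C(C)C)c(O)c1 | intermediate
30 | 7β,20-epoxyabieta-8,11,13-triene-2α,12-diyl diacetate | CC(=O)O[C@H]1CC(C)(C)[C@@H]2C[C@@H]3OC[C@@]2(C1)c1c3cc(C(C)C)c(OC(C)=O)c1 | intermediate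
31 | 2α-acetoxy-7β,20-epoxyabieta-8,11,13-trien-12-ol | CC(=O)O[C@H]1CC(C)(C)[C@@H]2C[C@@H]3OC[C@@]2(C1)c1c3cc(C(C)C)c(O)c1 | intermediate
32 | 2α-acetoxy-7β,20-epoxyabieta-8,13-diene-11,12-dione (not isolated) | CC(=O)O[C@H]1CC(C)(C)[C@@H]2C[C@@H]3OC[C@@]2(C1)C1=C3C=C(C(C)C)C(=O)C1=O | intermediate
33 | 2α-acetoxy-7β,20-epoxyabieta-8,11,13-triene-11,12-diol | CC(=O)O[C@H]1CC(C)(C)[C@@H]2C[C@@H]3OC[C@@]2(C1)c1c3cc(C(C)C)c(O)c1O | target

## Step count and risks

Total: 19 steps. Longest linear sequence: 16 steps (steps 1–4 and 8–19, from thymol); the side branch (steps 5–7) joins at step 8.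

The three steps most likely to fail:

**Step 11.** Heterolysis of the doubly activated C7–O bond may outrun the concerted shift, with loss of stereochemical fidelity or elimination. The shift may also stall, because a fully substituted ketene acetal carbon has to bond to a neopentyl alkene carbon through a strained boat. The fallback sets out from lactone 16 and comes back at acid 23; it takes the quaternary centre out of the sigmatropic step. Lactone 16 is enolised and silylated as in step 11 (through enolate 18) to (1S)-1-[(E)-3,3-dimethylpenta-1,4-dienyl]-7-isopropyl-6-methoxy-3-(trimethylsilyloxy)-1H-isochromene F1. Its shift makes only a tertiary centre at C10 and should run at lower temperature, through trimethylsilyl (1R,2R)-6-isopropyl-7-methoxy-2-(2-methylbut-3-en-2-yl)-1,2-dihydronaphthalene-1-carboxylate F2, to (1R,2R)-6-isopropyl-7-methoxy-2-(2-methylbut-3-en-2-yl)-1,2-dihydronaphthalene-1-carboxylic acid F3 after hydrolysis. Double deprotonation (LDA, 2.2 equiv, THF, 0 °C) gives the dilithium enediolate of that acid F4. Allyl bromide 17 should alkylate it on the face opposite the adjacent tert-alkyl group on C5, which places allyl trans to C4 and so gives 23. This fallback replaces steps 10 and 11; it still relies on the [3,3] shift, so it does not help if the boat cannot be reached at all.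

**Step 13.** Protonation is reversible, so the electron-rich styrene may oligomerise or the ring closure may stop at an unfavourable equilibrium. The fallback sets out from alcohol 24 and comes back at ether 25; it makes the closure irreversible. N-Iodosuccinimide (NaHCO3, MeCN/CH2Cl2, −20 °C) should attack the styrene in preference to the monosubstituted alkenes, and anti capture by the C20 hydroxyl at C7 would give 4-allyl-10-iodo-7-isopropyl-6-methoxy-9-(2-methylbut-3-en-2-yl)-3,4-dihydro-1H-1,4-ethanoisochromene (6α-iodo-7β,20-ether, iodine trans to the ether oxygen) F5. Radical deiodination (Bu3SnH, AIBN, toluene, 80 °C) then gives 25. The C6 radical is anti to the allyl group across C5–C10 and so cannot cyclise onto it.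

**Step 15.** Boron may be delivered to C3 as well as C2, or the hindered alkene may react too slowly. The fallback sets out from alkene 26 and comes back at alcohol 28; it takes the regiochemistry from trans-diaxial opening (Fürst–Plattner rule) and not from sterics at the alkene. Oxymercuration (Hg(OAc)2, THF/H2O, rt) on the open α face, with axial attack of water at C2 (C3 is neopentyl), would give 3α-(acetoxymercurio)-7β,20-epoxy-12-methoxyabieta-8,11,13-trien-2β-ol F6. Reduction in the same flask (NaBH4, aq. NaOH) gives 7β,20-epoxy-12-methoxyabieta-8,11,13-trien-2β-ol F7. Oxidation (Dess–Martin periodinane, CH2Cl2) gives 7β,20-epoxy-12-methoxyabieta-8,11,13-trien-2-one F8, which has no epimerisable α-centre. Meerwein–Ponndorf–Verley reduction under equilibrating conditions (Al(OiPr)3, iPrOH, reflux) should then favour the equatorial 2α-alcohol 28, since the 2β-hydroxyl is syn-axial to both C20 and the 4β-methyl.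

## Further compounds

F1 | step 11 | (1S)-1-[(E)-3,3-dimethylpenta-1,4-dienyl]-7-isopropyl-6-methoxy-3-(trimethylsilyloxy)-1H-isochromene | C[Si](C)(C)OC1=Cc2cc(OC)c(C(C)C)cc2[C@H](/C=C/C(C)(C)C=C)O1
F2 | step 11 | trimethylsilyl (1R,2R)-6-isopropyl-7-methoxy-2-(2-methylbut-3-en-2-yl)-1,2-dihydronaphthalene-1-carboxylate | C[Si](C)(C)OC(=O)[C@@H]1[C@H](C(C)(C)C=C)C=Cc2cc(C(C)C)c(OC)cc12
F3 | step 11 | (1R,2R)-6-isopropyl-7-methoxy-2-(2-methylbut-3-en-2-yl)-1,2-dihydronaphthalene-1-carboxylic acid | OC(=O)[C@@H]1[C@H](C(C)(C)C=C)C=Cc2cc(C(C)C)c(OC)cc12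
F4 | step 11 | dilithium enediolate of F3 | [Li]OC(O[Li])=C1[C@H](C(C)(C)C=C)C=Cc2cc(C(C)C)c(OC)cc12
F5 | step 13 | 4-allyl-10-iodo-7-isopropyl-6-methoxy-9-(2-methylbut-3-en-2-yl)-3,4-dihydro-1H-1,4-ethanoisochromene (6α-iodo-7β,20-ether) | C=CC(C)(C)[C@@H]2[C@@H](I)[C@@H]3OC[C@@]2(CC=C)c1c3cc(C(C)C)c(OC)c1
F6 | step 15 | 3α-(acetoxymercurio)-7β,20-epoxy-12-methoxyabieta-8,11,13-trien-2β-ol | O[C@@H]1[C@@H]([Hg]OC(C)=O)C(C)(C)[C@@H]2C[C@@H]3OC[C@@]2(C1)c1c3cc(C(C)C)c(OC)c1
F7 | step 15 | 7β,20-epoxy-12-methoxyabieta-8,11,13-trien-2β-ol | O[C@@H]1CC(C)(C)[C@@H]2C[C@@H]3OC[C@@]2(C1)c1c3cc(C(C)C)c(OC)c1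
F8 | step 15 | 7β,20-epoxy-12-methoxyabieta-8,11,13-trien-2-one | O=C1CC(C)(C)[C@@H]2C[C@@H]3OC[C@@]2(C1)c1c3cc(C(C)C)c(OC)c1
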